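The numbers of this flask are made up; the run is a simulation.

The vessel holds a slurry: solid substrate dissolves into starting material, free catalyst captures that as catalyst intermediate, the intermediate releases product and free catalyst, and two free catalyst can meet and become spent catalyst.

solid substrate 0.37 M; free catalyst 2.2 mol%; time 40 h

1. the product standing at 40 h, as a percentage of the solid substrate charged
2. concentration of starting material in solution at 40 h, in percent of saturation

- a step written with two of one species runs at k times the square of its concentration and takes two of it each time
- given per volume of solution although it is solid: solid substrate
- at the start none of the solid substrate is in solution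
- starting material means what is dissolved; the solid is not counted in it
- run time (flask): 40 h

    starting material + free catalyst → catalyst intermediate (k1 = 7.33 L mol⁻¹ h⁻¹)
    catalyst intermediate → free catalyst + product (k2 = 1.06 h⁻¹)
    solid substrate ⇌ starting material, rate k3*(cs3 - [starting material]) while solid is left; crystals form when [starting material] > cs3 (cs3 = 0.25 M, k3 = 0.173 h⁻¹)
    2 free catalyst → spent catalyst (k4 = 5.15 L mol⁻¹ h⁻¹)

My reckoning freezes the dissolved level at the solubility. There, capture over release gives K = 1.73 intermediate per free catalyst, so the share K/(K+one) of the living catalyst is working. Loss strikes the free part, so from the charge c = 0.00814 M the living catalyst falls as c/(one + t/τ), with τ = 88.8 h.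

Now define S, the catalyst's draw on the solution over the feed of the solid into an empty solution, 0.0432 M h⁻¹: S = 8.71% at 40 h. In a steady state feed equals draw, so the solution stands short of saturation by the fraction S, which gives 91.3%. The draw is 0.00377 M h⁻¹. Run from the dissolving time 5.78 h onward, it gives 34.9%. Holding the catalyst at its 40 h value is my allowance for early losses.

Was one number enough? Solution and product together need 96.5% of the charge, so in this reckoning some solid still stands at 40 h.

The forecast gave 36% (32% to 40%) and 92% (86% to 96%), on this ground: “Dissolution brings the starting material up to a near-steady level just below saturation”. The simulation gives 35.4% and 92.5%.

At 40.0 h this flask makes catalyst intermediate at 0.993 times the rate it uses it up, and its solution stands 7.50% short of saturation, against S of 8.71%. In the same flask read at 15 h, S is 10.8%, which over the time after 5.78 h gives 11.7% product, and that flask holds 12.5%.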